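**Retrosynthetic overview**
- The strategy rests on the tertiary benzylic carbinol carbon of the target. It carries the OH, the 2-methoxy-4-methylphenyl ring and two identical CH2–O–C(=O)iPr arms, and the benzene ring is the only ring.
- Both ester C–O bonds are cut. One arm's O–CH2 bond comes from isobutyrate attack on the CH2 of a 2,2-disubstituted oxirane, and the other arm is carried as a CH2–OSi ether and acylated last.
- The oxirane comes from methylene transfer by a sulfur ylide to an aryl α-silyloxy ketone, which forms the C(carbinol)–CH2 bond of the second arm.
- The ketone comes from the aryllithium of 1-bromo-2-methoxy-4-methylbenzene and (tert-butyldimethylsilyloxy)acetaldehyde, followed by oxidation.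
- Ring order: the arene is bought; the oxirane is the only ring made (step 3) and is opened again in step 4.

Key step: step 3

Remark: the carbinol carbon of the target carries two identical arms, so the target has no stereocentre; the chiral intermediates are carried as racemates.

**Route**

Step 1
Reactants: 1 1-bromo-2-methoxy-4-methylbenzene; 2 (tert-butyldimethylsilyloxy)acetaldehyde
Product: 4 2-[(tert-butyldimethylsilyl)oxy]-1-(2-methoxy-4-methylphenyl)ethan-1-ol (racemic), via (2-methoxy-4-methylphenyl)lithium 3 (not isolated)
Conditions: n-BuLi, THF, −78 °C; then 2, −78 °C; NH4Cl aq at −78 °C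
Reagents that add atoms: none
Why: Bromine–lithium exchange is fast at −78 °C and the aryllithium, stabilised by its ortho-methoxy group, should add 1,2 to the aldehyde (organolithium addition to a carbonyl); the new carbinol centre forms as a racemate and is removed by the oxidation in step 2.

Step 2
Reactants: 4 2-[(tert-butyldimethylsilyl)oxy]-1-(2-methoxy-4-methylphenyl)ethan-1-ol (racemic)
Product: 5 2-[(tert-butyldimethylsilyl)oxy]-1-(2-methoxy-4-methylphenyl)ethan-1-one
Conditions: Dess–Martin periodinane, pyridine, CH2Cl2, 0 °C → rt
Reagents that add atoms: none
Why: Dess–Martin oxidation of a secondary benzylic alcohol under pyridine-buffered conditions should give the aryl ketone without touching the silyl ether or the electron-rich arene, and the only stereocentre is erased.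

Step 3
Reactants: 5 2-[(tert-butyldimethylsilyl)oxy]-1-(2-methoxy-4-methylphenyl)ethan-1-one; 6 trimethylsulfonium iodide
Product: 9 2-{[(tert-butyldimethylsilyl)oxy]methyl}-2-(2-methoxy-4-methylphenyl)oxirane (racemic), via dimethylsulfonium methylide 7 (not isolated), via sulfonium betaine 8 (not isolated)
Conditions: 6 (1.5 equiv), KOtBu (1.4 equiv), DMSO–THF, 0 °C; then 5, 0 °C → rt; work-up and chromatography on Et3N-deactivated silica
Reagents that add atoms: trimethylsulfonium iodide (compound 6), C[S+](C)C.[I-]
Why: KOtBu deprotonates 6 to the ylide 7, whose carbon adds to the carbonyl of 5 to give the betaine 8, and the alkoxide of 8 then expels dimethyl sulfide by intramolecular SN2 displacement; this is the Corey–Chaykovsky epoxidation of an aryl ketone. The oxirane closes 3-exo-tet, and the step forms the bond from the carbinol carbon to the second methylene. The new quaternary centre forms as a racemate under no control, which is harmless because it becomes the non-stereogenic carbinol carbon once both arms carry the same ester. The step needs carbonyl addition to win over deprotonation of the α-CH2: the unstabilised ylide is a weaker base than the ketone enolate and adds irreversibly, the α-oxygen raises the electrophilicity of the carbonyl, and keeping 6 in slight excess over KOtBu leaves no free tert-butoxide. A silyl ether on the α-oxygen, unlike an ester, offers the betaine alkoxide no acyl group to take up.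

Step 4
Reactants: 9 2-{[(tert-butyldimethylsilyl)oxy]methyl}-2-(2-methoxy-4-methylphenyl)oxirane (racemic); 10 isobutyric acid
Product: 12 3-[(tert-butyldimethylsilyl)oxy]-2-hydroxy-2-(2-methoxy-4-methylphenyl)propyl 2-methylpropanoate (racemic), via cesium isobutyrate 11 (not isolated)
Conditions: 10 (3 equiv), Cs2CO3 (1 equiv), DMF, rt (CO2 release); then 9, 80 °C
Reagents that add atoms: isobutyric acid (compound 10), CC(C)C(=O)O
Why: Carboxylate ring-opening of an epoxide by SN2 attack of 11 at the unsubstituted CH2; with no Lewis or strong Brønsted acid present the fully substituted benzylic carbon should not ionise, and the one equivalent of free 10 protonates the tertiary alkoxide as it forms, which holds back silyl and acyl migration.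

Step 5
Reactants: 12 3-[(tert-butyldimethylsilyl)oxy]-2-hydroxy-2-(2-methoxy-4-methylphenyl)propyl 2-methylpropanoate (racemic)
Product: 13 2,3-dihydroxy-2-(2-methoxy-4-methylphenyl)propyl 2-methylpropanoate (racemic)
Conditions: Bu4NF, AcOH, THF, 0 °C → rt
Reagents that add atoms: none
Why: Fluoride-mediated desilylation driven by the strong Si–F bond; the acetic acid buffer keeps the medium from turning basic so the isobutyrate should survive, and any shift of the acyl group between the two primary oxygens only interconverts the enantiomers of racemic 13.

Step 6
Reactants: 13 2,3-dihydroxy-2-(2-methoxy-4-methylphenyl)propyl 2-methylpropanoate (racemic)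
Product: 14 2-hydroxy-2-(2-methoxy-4-methylphenyl)propane-1,3-diyl bis(2-methylpropanoate) (achiral target)
Conditions: isobutyryl chloride (1.1 equiv), pyridine, CH2Cl2, 0 °C
Reagents that add atoms: isobutyryl chloride, CC(C)C(=O)Cl
Why: Nucleophilic acyl substitution through the acylpyridinium ion; the primary hydroxyl is acylated far faster than the hindered tertiary benzylic one, so a slight excess of acyl chloride at 0 °C should esterify only the primary position and give the achiral target.

**Compound list**
1 | 1-bromo-2-methoxy-4-methylbenzene | COc1cc(C)ccc1Br | starting material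
2 | (tert-butyldimethylsilyloxy)acetaldehyde | O=CCO[Si](C)(C)C(C)(C)C | starting material
3 | (2-methoxy-4-methylphenyl)lithium (not isolated) | [Li]c1ccc(C)cc1OC | intermediate
4 | 2-[(tert-butyldimethylsilyl)oxy]-1-(2-methoxy-4-methylphenyl)ethan-1-ol (racemic) | COc1cc(C)ccc1C(O)CO[Si](C)(C)C(C)(C)C | intermediate
5 | 2-[(tert-butyldimethylsilyl)oxy]-1-(2-methoxy-4-methylphenyl)ethan-1-one | COc1cc(C)ccc1C(=O)CO[Si](C)(C)C(C)(C)C | intermediate
6 | trimethylsulfonium iodide | C[S+](C)C.[I-] | starting material
7 | dimethylsulfonium methylide (not isolated) | C[S+](C)[CH2-] | intermediate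
8 | sulfonium betaine, alkoxide–sulfonium zwitterion (racemic, not isolated) | COc1cc(C)ccc1C([O-])(CO[Si](C)(C)C(C)(C)C)C[S+](C)C | intermediate
9 | 2-{[(tert-butyldimethylsilyl)oxy]methyl}-2-(2-methoxy-4-methylphenyl)oxirane (racemic) | COc1cc(C)ccc1C1(CO[Si](C)(C)C(C)(C)C)CO1 | intermediate
10 | isobutyric acid (2-methylpropanoic acid) | CC(C)C(=O)O | starting material
11 | cesium isobutyrate (not isolated) | CC(C)C(=O)[O-].[Cs+] | intermediate
12 | 3-[(tert-butyldimethylsilyl)oxy]-2-hydroxy-2-(2-methoxy-4-methylphenyl)propyl 2-methylpropanoate (racemic) | COc1cc(C)ccc1C(O)(CO[Si](C)(C)C(C)(C)C)COC(=O)C(C)C | intermediate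
13 | 2,3-dihydroxy-2-(2-methoxy-4-methylphenyl)propyl 2-methylpropanoate (racemic) | COc1cc(C)ccc1C(O)(CO)COC(=O)C(C)C | intermediate
14 | 2-hydroxy-2-(2-methoxy-4-methylphenyl)propane-1,3-diyl bis(2-methylpropanoate) (achiral) | COc1cc(C)ccc1C(O)(COC(=O)C(C)C)COC(=O)C(C)C | target

**Step count**
Total steps: 6. Longest linear sequence: 6 steps (1 → 14).

**Steps most likely to fail**

1. Step 3 (key step). The crowded ortho-substituted aryl ketone may take up the ylide slowly, so that ylide decay, deprotonation at the α-CH2 or silyl transfer competes. The electron-rich aryl oxirane may also rearrange to an aldehyde on contact with acid during isolation. The fallback sets out from 5 and comes back at 12 without handling any oxirane. Wittig methylenation of 5 (Ph3PCH3Br, KOtBu, THF, 0 °C → rt) would give the alkene tert-butyl{[2-(2-methoxy-4-methylphenyl)prop-2-en-1-yl]oxy}dimethylsilane F1. Catalytic dihydroxylation (K2OsO4·2H2O, N-methylmorpholine N-oxide, acetone–H2O, rt) would then install both oxygens at once and give 3-[(tert-butyldimethylsilyl)oxy]-2-(2-methoxy-4-methylphenyl)propane-1,2-diol F2 (racemic). Acylation of its primary hydroxyl (isobutyryl chloride, pyridine, CH2Cl2, 0 °C) would give 12.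

2. Step 4. Opening may be slow at the CH2 next to a quaternary carbon, and on prolonged heating the oxirane may ionise at the benzylic carbon, leading to attack at the wrong carbon or to rearrangement; the alkoxide may also trigger silyl or acyl migration. The fallback sets out from 9 and comes back at 14, and replaces the carboxylate by hydroxide so that regiochemistry no longer matters. Bu4NF (THF, 0 °C) would free [2-(2-methoxy-4-methylphenyl)oxiran-2-yl]methanol F3 (racemic). Hydrolysis (KOH, DMSO–H2O, 80 °C) would give 2-(2-methoxy-4-methylphenyl)propane-1,2,3-triol F4, since attack at either oxirane carbon, before or after a degenerate Payne shift, leads to the same triol. Isobutyryl chloride (2.2 equiv) and pyridine in CH2Cl2 at 0 °C would then acylate the two primary hydroxyls and leave the tertiary one, giving 14.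

3. Step 1. The α-silyloxy aldehyde may be enolised by the aryllithium or may arrive partly as oligomer or hydrate that quenches it, and the lithium alkoxide may pass its silyl group between the two oxygens if allowed to warm. The fallback sets out from 1 (as its aryllithium 3) and comes back at 5, so that step 2 is no longer needed. Commercial methyl glycolate would be silylated (TBSCl, imidazole, DMF, rt) to methyl 2-[(tert-butyldimethylsilyl)oxy]acetate F5. This would be converted (MeNHOMe·HCl, iPrMgCl, THF, −20 °C) into the Weinreb amide 2-[(tert-butyldimethylsilyl)oxy]-N-methoxy-N-methylacetamide F6. Addition of 3 to this amide (THF, −78 °C, then NH4Cl aq) would give 5 through a chelated tetrahedral adduct that neither over-adds nor enolises.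

**Further compounds**
F1 | step 3 | tert-butyl{[2-(2-methoxy-4-methylphenyl)prop-2-en-1-yl]oxy}dimethylsilane | COc1cc(C)ccc1C(=C)CO[Si](C)(C)C(C)(C)C
F2 | step 3 | 3-[(tert-butyldimethylsilyl)oxy]-2-(2-methoxy-4-methylphenyl)propane-1,2-diol (racemic) | COc1cc(C)ccc1C(O)(CO)CO[Si](C)(C)C(C)(C)C
F3 | step 4 | [2-(2-methoxy-4-methylphenyl)oxiran-2-yl]methanol (racemic) | COc1cc(C)ccc1C1(CO)CO1
F4 | step 4 | 2-(2-methoxy-4-methylphenyl)propane-1,2,3-triol | COc1cc(C)ccc1C(O)(CO)CO
F5 | step 1 | methyl 2-[(tert-butyldimethylsilyl)oxy]acetate | COC(=O)CO[Si](C)(C)C(C)(C)C
F6 | step 1 | 2-[(tert-butyldimethylsilyl)oxy]-N-methoxy-N-methylacetamide | CON(C)C(=O)CO[Si](C)(C)C(C)(C)C
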